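G lost reappears as J: Saturday's last readings, 72.7% of J and 27.0% of G, sum to 99.7% of the charge, against a scatter of 1 percentage point per reading. That balance holds, so the open question is how long D keeps working.

| flask | G | D | remark | time |
|---|---|---|---|---|
| Tuesday's | 0.0078 M | 0.48 µM | run made earlier |  |
| Wednesday's | 0.024 M | 0.48 µM | run made earlier |  |
| Saturday's | 0.051 M | 0.48 µM | run made earlier |  |
| Friday's | 0.020 M | 0.52 µM | run made earlier |  |
| birch | 0.010 M | 0.48 µM |  | 5.0 h |
| cedar | 0.012 M | 0.80 µM |  | 5.0 h |
| alder | 0.012 M | 0.25 µM |  | 5.0 h |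
| maple | 0.020 M | 0.48 µM |  | 5.0 h |
| oak | 0.060 M | 1.5 µM |  | 5.0 h |
| ash | 0.030 M | 1.0 µM |  | 5.0 h |

| run | time / h | J / % | G / % |
|---|---|---|---|
| Tuesday's | 1.33 | 17.6 | 84.2 |
| Tuesday's | 2.50 | 22.0 | 77.0 |
| Tuesday's | 4.00 | 29.4 | 70.0 |
| Tuesday's | 5.00 | 32.9 | 65.1 |
| Wednesday's | 0.417 | 15.3 | 82.3 |
| Wednesday's | 1.00 | 30.6 | 67.2 |
| Wednesday's | 2.00 | 49.6 | 50.3 |
| Wednesday's | 5.00 | 64.4 | 33.0 |
| Saturday's | 1.33 | 29.6 | 70.7 |
| Saturday's | 2.50 | 53.1 | 50.1 |
| Saturday's | 4.00 | 68.6 | 31.6 |
| Saturday's | 5.00 | 72.7 | 27.0 |
| Friday's | 0.667 | 23.5 | 74.1 |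
| Friday's | 2.00 | 47.5 | 50.9 |
| Friday's | 3.00 | 56.1 | 44.3 |
| Friday's | 5.00 | 64.4 | 34.5 |

(scatter of a reading: 1 percentage point)



1. the flasks put in order of amount of J, in percent of the G charged, best first, at 5.0 h (birch / cedar / alder / maple / oak / ash)
2. the amount of J, in percent of the G charged of the flask you put first, at 5.0 h
3. the amount of J, in percent of the G charged of the flask you put last, at 5.0 h

*Does D last?* Compare two runs at equal [D]. Saturday's comes down to 0.0138 M at 5.00 h. Interpolating between its readings, it passes 0.024 M at 2.75 h, so that stretch takes it 2.25 h. Wednesday's starts at 0.024 M and covers the same stretch in 1.58 h, so the later passage is slower.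

*What do you read from that?* The midpoints of the two passages lie 3.08 h apart. Taking the loss as first-order gives a decay constant of 0.115 h⁻¹ and a half-life of D of about 6.03 h. This is a reading, with the scatter of the readings in it.

*What do you carry forward?* The live time: the hours of fresh D that equal the hours elapsed, which is one minus the surviving fraction, divided by the decay constant. At 5.0 h it is 3.80 h, and at 2.00 h it is 1.79 h. My rule is that equal [G] and equal [D] times live time give equal progress.

*Where is that weak?* It assumes rate proportional to [D], and the runs span only 0.48 µM to 0.52 µM, while alder holds about half of Wednesday's [D].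

*Use it on alder.* Wednesday's holds 0.0121 M of G at 2.00 h, close to alder's charge of 0.012 M. Alder's whole allowance, its [D] times its live time, stands to Wednesday's remaining allowance, its [D] times its remaining live time, at a ratio of 0.982. So alder should end at Wednesday's final [G], which gives J of 34.0%.

The forecast orders the flasks oak > ash > maple > cedar > birch > alder. It gives oak 90% (84% to 95%) and alder 36% (29% to 43%), allowing “an effective time of about 5 h at low J, falling to about 3.6 h at high J”. My alder is lower, inside that range.

    G + D → J + D, rate k1*[G]^3*[D]/(1 + ([G]/Kh1)^3) (17.0 mM, k = 1.60 × 10⁶ L³ mol⁻³ s⁻¹)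
    D → Q (k = 0.00210 min⁻¹)

The flasks came out as oak > ash > maple > cedar > birch > alder, with oak at 91.9% and alder at 34.0%, the forecast's order. The neighbour is alder charged with 0.020 M of G, which is Friday's [G]. Its [D] times live time at 5.0 h stands to Friday's at 2.00 h at a ratio of 1.02, so the reckoning reads off Friday's J at that time, 47.5%. The neighbour flask gives J of 48.1%.

The earlier runs and the new flask are simulated from invented constants; noise was put on by code.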